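**Strategy.** The cyclohexene ring is cut at C1–C2 and C4–C5 (target numbering: C1 quaternary carbinol carrying C7H2OBz, C2 and C5 benzoyloxy carbons, C3=C4 the ring alkene, C6 the CHOH carbon). These two bonds flank the allyl unit C2–C3=C4, which sits between a homoallylic tertiary alcohol (C1) and an allylic oxygen (C5): the signature of a double carbonyl allylboration. A (Z)-1,3-diboryl-1-alkoxypropene (C2–C4) and a keto-aldehyde (C5–C6–C1–C7), cut from benzylidene-glucose by glycol cleavage and held as a 2-phenyl-1,3-dioxan-5-one, are joined in one [3+3] operation: allylboration of the aldehyde, then ring-closing allylboration of the ketone. C1, C2 and C5 come from the reagent by chirality transfer; C6 comes from glucose.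

Key step: step 7

Remark: Matteson homologation of (R,R)-1,2-dicyclohexylethanediol boronic esters is taken to give the (αS)-chloride, the usual sense for this diol; the route needs the (1S)-chloride in step 5 and, after inversion, the (1R)-ether in step 6.

Step 1
Reactants: 1 4,6-O-[(R)-benzylidene]-D-glucopyranose
Product: 3 2,4-O-[(R)-benzylidene]-D-erythrose, via 3-O-formyl-2,4-O-benzylidene-D-erythrose 2 (not isolated)
Conditions: NaIO4 (2.1 equiv), H2O, 0 °C to rt
Reagents that add atoms: none
Why: Malaprade glycol cleavage cuts C1–C2 and C2–C3 of the pyranose (the anomeric carbon leaves through formate ester 2, which hydrolyses in the aqueous medium), while the 4,6-acetal keeps O4 and O6 out of reach, so C4 and C5 of glucose and the acetal carbon pass unchanged into 3.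

Step 2
Reactants: 3 2,4-O-[(R)-benzylidene]-D-erythrose
Product: 4 (2R,4S)-5-oxo-2-phenyl-1,3-dioxane-4-carbaldehyde
Conditions: Dess–Martin periodinane (1.3 equiv), CH2Cl2, 0 °C to rt; used at once
Reagents that add atoms: none
Why: Dess–Martin oxidation should convert the only hydroxyl into the ketone without touching the aldehyde; the carbon between the two carbonyls (future C6) can enolise but should return to the same epimer, because only that one has the formyl and 2-phenyl groups both equatorial on the 1,3-dioxane.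

Step 3
Reactants: 5 tetrahydroxydiboron; 6 (1R,2R)-1,2-dicyclohexylethane-1,2-diol (2 equiv)
Product: 7 (4R,4′R,5R,5′R)-4,4′,5,5′-tetracyclohexyl-2,2′-bi(1,3,2-dioxaborolane)
Conditions: toluene, reflux, Dean–Stark trap
Reagents that add atoms: none
Why: Condensation (boronic esterification) of the B–OH groups with the 1,2-diol is driven by azeotropic removal of water and touches no stereocentre.

Step 4
Reactants: 7 (4R,4′R,5R,5′R)-4,4′,5,5′-tetracyclohexyl-2,2′-bi(1,3,2-dioxaborolane); 8 acetylene
Product: 9 (Z)-1,2-bis[(4R,5R)-4,5-dicyclohexyl-1,3,2-dioxaborolan-2-yl]ethene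
Conditions: Pt(PPh3)4 (3 mol %), acetylene (1 atm), DMF, 80 °C
Reagents that add atoms: none
Why: Platinum-catalysed diboration of an alkyne adds the B–B bond across one face of acetylene (syn addition), which should fix the Z geometry that later becomes the cis ring alkene C3=C4.

Step 5
Reactants: 9 (Z)-1,2-bis[(4R,5R)-4,5-dicyclohexyl-1,3,2-dioxaborolan-2-yl]ethene
Product: 10 (4R,5R)-2-[(1S,2Z)-1-chloro-3-[(4R,5R)-4,5-dicyclohexyl-1,3,2-dioxaborolan-2-yl]prop-2-en-1-yl]-4,5-dicyclohexyl-1,3,2-dioxaborolane
Conditions: CH2Cl2 (1.1 equiv), n-BuLi (1.0 equiv), THF, −100 °C; then ZnCl2 (0.7 equiv), −100 °C to rt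
Reagents that add atoms: dichloromethyllithium, [Li]C(Cl)Cl (made in the flask from dichloromethane, ClCCl, and n-BuLi)
Why: Matteson homologation: one equivalent of LiCHCl2 forms a borate at one boron (the anionic mono-borate disfavours a second addition), the ZnCl2-promoted 1,2-shift of the alkenyl group keeps the Z geometry and expels chloride, and the (R,R)-diol directs the new B–CHCl centre to (S).

Step 6
Reactants: 10 (4R,5R)-2-[(1S,2Z)-1-chloro-3-[(4R,5R)-4,5-dicyclohexyl-1,3,2-dioxaborolan-2-yl]prop-2-en-1-yl]-4,5-dicyclohexyl-1,3,2-dioxaborolane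
Product: 11 (4R,5R)-2-[(1R,2Z)-3-[(4R,5R)-4,5-dicyclohexyl-1,3,2-dioxaborolan-2-yl]-1-[(4-methoxybenzyl)oxy]prop-2-en-1-yl]-4,5-dicyclohexyl-1,3,2-dioxaborolane
Conditions: 4-methoxybenzyl alcohol (1.1 equiv), NaH (1.1 equiv), THF–DMSO, 0 °C to rt
Reagents that add atoms: sodium 4-methoxybenzyl oxide, [Na+].[O-]Cc1ccc(OC)cc1 (made in the flask from 4-methoxybenzyl alcohol, OCc1ccc(OC)cc1, and NaH)
Why: Matteson alkoxide displacement: the alkoxide adds to boron and migrates to carbon with loss of chloride, a substitution with inversion that should give the (R)-α-alkoxy allylboronate (future C2, the centre that relays all new stereochemistry).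

Step 7
Reactants: 4 (2R,4S)-5-oxo-2-phenyl-1,3-dioxane-4-carbaldehyde; 11 (4R,5R)-2-[(1R,2Z)-3-[(4R,5R)-4,5-dicyclohexyl-1,3,2-dioxaborolan-2-yl]-1-[(4-methoxybenzyl)oxy]prop-2-en-1-yl]-4,5-dicyclohexyl-1,3,2-dioxaborolane (1.1 equiv)
Product: 13 trans-fused benzylidene-protected PMB ether diol (carbocycle C1–C6 closed; OH at C1 and C5), via allylboronate adduct 12 (not isolated)
Conditions: toluene, 4 Å molecular sieves, rt, then 80 °C; H2O work-up
Reagents that add atoms: none
Why: Proposed new method: the allylic C–B bond of 11 should add to the aldehyde of 4 through a closed chair transition state (allylboration, syn-SE2′) and form C4–C5, giving 12, whose new C4–B bond is again allylic; on warming, this boronate should allylborate the dioxanone carbonyl within the molecule and form C1–C2, so that one reagent makes both bonds (closest known type: double allylboration of two carbonyl groups with γ-boryl allylboron reagents, here with an α-alkoxy group and a ring-closing second stage). The carbocycle closes in a six-membered mode in which C2, C3 and C4 all become ring atoms, through a boat-shaped bicyclo[2.2.2]-type transition state (boron on C4 bound to the C1 carbonyl oxygen), and equatorial attack on the dioxanone gives the trans ring fusion. C5 is set by the (R)-boron-bearing carbon of 11: the cis-boryl group must sit axial in the chair, which forces the OPMB group equatorial and thereby fixes both the aldehyde face (5R, against the Felkin preference of 4) and the (E)-enol ether of 12. C1 is set by the C4–B centre of 12, because the carbonyl oxygen is delivered on the boron-bearing face (OH trans to O5 and cis to O6), and C2 by the (E)-enol ether geometry (OPMB cis to the C1 hydroxyl). The step needs aldehyde-before-ketone chemoselectivity, which the reactivity gap secures, and a stable C6 centre although it lies between two carbonyls, which the 2-phenyl-1,3-dioxane secures by holding the side chain equatorial.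

Step 8
Reactants: 13 trans-fused benzylidene-protected PMB ether diol
Product: 14 benzylidene-protected triol (OH at C1, C2 and C5)
Conditions: DDQ (1.3 equiv), CH2Cl2–H2O (10:1), 0 °C
Reagents that add atoms: none
Why: Oxidative cleavage of the PMB ether (benzylic hydride abstraction by DDQ, then hydrolysis of the oxocarbenium ion by the water present) should free the C2 hydroxyl and leave the benzylidene acetal, the alkene and all stereocentres untouched.

Step 9
Reactants: 14 benzylidene-protected triol
Product: 15 benzylidene-protected C2,C5-dibenzoate (C1 hydroxyl free)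
Conditions: BzCl (2.4 equiv), pyridine, DMAP (cat.), CH2Cl2, 0 °C to rt
Reagents that add atoms: benzoyl chloride, O=C(Cl)c1ccccc1
Why: Acylation of the two secondary allylic hydroxyls proceeds with retention (only O–H bonds are broken), while the tertiary C1 hydroxyl is too hindered to react.

Step 10
Reactants: 15 benzylidene-protected C2,C5-dibenzoate
Product: 16 (1S,2R,5R,6S)-1,6-dihydroxy-1-(hydroxymethyl)cyclohex-3-ene-2,5-diyl dibenzoate
Conditions: AcOH–H2O (4:1), 45 °C
Reagents that add atoms: none
Why: Acid-catalysed acetal hydrolysis should release the C6 and C7 hydroxyls under conditions mild enough to leave the allylic benzoates in place.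

Step 11
Reactants: 16 (1S,2R,5R,6S)-1,6-dihydroxy-1-(hydroxymethyl)cyclohex-3-ene-2,5-diyl dibenzoate
Product: 17 [(1S,2R,5R,6S)-2,5-bis(benzoyloxy)-1,6-dihydroxycyclohex-3-en-1-yl]methyl benzoate (CNP0128482.1)
Conditions: BzCl (1.05 equiv), pyridine, CH2Cl2, −30 °C to 0 °C
Reagents that add atoms: benzoyl chloride, O=C(Cl)c1ccccc1
Why: Selective acylation with one equivalent of BzCl at low temperature should take the primary C7 hydroxyl ahead of the hindered secondary C6 and tertiary C1 hydroxyls and give the target.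

**Compound list**

1 | 4,6-O-[(R)-benzylidene]-D-glucopyranose | O[C@H]([C@@H](O)C(O)O3)[C@@H]1O[C@H](c2ccccc2)OC[C@H]13 | starting material
2 | 3-O-formyl-2,4-O-benzylidene-D-erythrose, (2R,4R,5R)-4-formyl-2-phenyl-1,3-dioxan-5-yl formate | O=C[C@@H]1O[C@H](c2ccccc2)OC[C@H]1OC=O | intermediate
3 | 2,4-O-[(R)-benzylidene]-D-erythrose, (2R,4R,5R)-5-hydroxy-2-phenyl-1,3-dioxane-4-carbaldehyde | O=C[C@@H]1O[C@H](c2ccccc2)OC[C@H]1O | intermediate
4 | (2R,4S)-5-oxo-2-phenyl-1,3-dioxane-4-carbaldehyde | O=C[C@@H]1O[C@H](c2ccccc2)OCC1=O | intermediate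
5 | tetrahydroxydiboron | OB(O)B(O)O | starting material
6 | (1R,2R)-1,2-dicyclohexylethane-1,2-diol | O[C@H](C1CCCCC1)[C@H](O)C1CCCCC1 | starting material
7 | (4R,4′R,5R,5′R)-4,4′,5,5′-tetracyclohexyl-2,2′-bi(1,3,2-dioxaborolane) | B1(O[C@H](C2CCCCC2)[C@@H](C2CCCCC2)O1)B1O[C@H](C2CCCCC2)[C@@H](C2CCCCC2)O1 | intermediate
8 | acetylene | C#C | starting material
9 | (Z)-1,2-bis[(4R,5R)-4,5-dicyclohexyl-1,3,2-dioxaborolan-2-yl]ethene | O1[C@H](C2CCCCC2)[C@@H](C2CCCCC2)OB1/C=C\B1O[C@H](C2CCCCC2)[C@@H](C2CCCCC2)O1 | intermediate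
10 | (4R,5R)-2-[(1S,2Z)-1-chloro-3-[(4R,5R)-4,5-dicyclohexyl-1,3,2-dioxaborolan-2-yl]prop-2-en-1-yl]-4,5-dicyclohexyl-1,3,2-dioxaborolane | Cl[C@H](/C=C\B1O[C@H](C2CCCCC2)[C@@H](C2CCCCC2)O1)B1O[C@H](C2CCCCC2)[C@@H](C2CCCCC2)O1 | intermediate
11 | (4R,5R)-2-[(1R,2Z)-3-[(4R,5R)-4,5-dicyclohexyl-1,3,2-dioxaborolan-2-yl]-1-[(4-methoxybenzyl)oxy]prop-2-en-1-yl]-4,5-dicyclohexyl-1,3,2-dioxaborolane | COc1ccc(CO[C@@H](/C=C\B2O[C@H](C3CCCCC3)[C@@H](C3CCCCC3)O2)B2O[C@H](C3CCCCC3)[C@@H](C3CCCCC3)O2)cc1 | intermediate
12 | (2R,4S)-4-[(1R,2S,3E)-1-(boryloxy)-2-boryl-4-[(4-methoxybenzyl)oxy]but-3-en-1-yl]-2-phenyl-1,3-dioxan-5-one, boryl = (4R,5R)-4,5-dicyclohexyl-1,3,2-dioxaborolan-2-yl | COc1ccc(CO/C=C/[C@H](B2O[C@H](C3CCCCC3)[C@@H](C3CCCCC3)O2)[C@@H](OB2O[C@H](C3CCCCC3)[C@@H](C3CCCCC3)O2)[C@@H]2O[C@H](c3ccccc3)OCC2=O)cc1 | intermediate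
13 | trans-fused bicyclic diol: target carbocycle with free OH at C1 and C5, PMB ether at O2, and O6 and O7 joined by the (R)-benzylidene acetal; C1, C2, C5 and C6 arranged as in 17 | O1C[C@@]2(O)[C@H](OCc3ccc(OC)cc3)C=C[C@@H](O)[C@@H]2O[C@@H]1c1ccccc1 | intermediate
14 | triol: as 13 with free OH at C2 | O1C[C@@]2(O)[C@H](O)C=C[C@@H](O)[C@@H]2O[C@@H]1c1ccccc1 | intermediate
15 | C2,C5-dibenzoate: as 14 with benzoates at O2 and O5, C1 hydroxyl free | O1C[C@@]2(O)[C@H](OC(=O)c3ccccc3)C=C[C@@H](OC(=O)c3ccccc3)[C@@H]2O[C@@H]1c1ccccc1 | intermediate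
16 | (1S,2R,5R,6S)-1,6-dihydroxy-1-(hydroxymethyl)cyclohex-3-ene-2,5-diyl dibenzoate | OC[C@@]1(O)[C@H](OC(=O)c2ccccc2)C=C[C@@H](OC(=O)c2ccccc2)[C@@H]1O | intermediate
17 | [(1S,2R,5R,6S)-2,5-bis(benzoyloxy)-1,6-dihydroxycyclohex-3-en-1-yl]methyl benzoate | O=C(OC[C@@]1(O)[C@H](OC(=O)c2ccccc2)C=C[C@@H](OC(=O)c2ccccc2)[C@@H]1O)c1ccccc1 | target

**Totals.** Total step count: 11. Longest linear sequence: 9 steps (steps 3 to 11, from 5 and 6); the branch from 1 runs through 7 steps (1, 2, 7 to 11).

**Steps most likely to fail**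

Step 7 (Proposed new method). Three processes may spoil it. The first allylboration may be slow, because the boronate is α-alkoxy-substituted and carries a cis boryl group, and the enolisable keto-aldehyde may degrade meanwhile. Reagent control over the aldehyde face may be incomplete, giving Felkin addition. The boat-type ring closure may lose to intermolecular allylboration. The fallback uses known reactions only and runs from 4 back to 15. Nozaki–Hiyama–Kishi vinylation of the aldehyde of 4 (vinyl bromide, CrCl2, NiCl2 cat., DMF; the ketone is left alone) should give the Felkin allylic alcohol (2R,4S)-4-[(1S)-1-hydroxyprop-2-en-1-yl]-2-phenyl-1,3-dioxan-5-one F1. Indium-mediated Barbier addition of 3-bromopropenyl benzoate to the ketone (In, THF–H2O) should give the diene 5-[1-(benzoyloxy)prop-2-enyl]-5-hydroxy-4-[(1S)-1-hydroxyprop-2-enyl]-2-phenyl-1,3-dioxane F2, with C1 and C2 as in 17 after separation of diastereomers. Ring-closing metathesis with the second-generation Grubbs catalyst closes C3=C4 to the C5-epimeric C2-monobenzoate F3. Mitsunobu esterification (PPh3, DIAD, benzoic acid) inverts C5 while installing its benzoate and arrives at 15.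

Step 2. Oxidation of the hydrated or dimeric hydroxy-aldehyde may stray to the aldehyde carbon or stall, and the β-keto aldehyde may be lost on handling. The fallback runs from 3 back to 4 and unveils the aldehyde last. Wittig methylenation (Ph3P=CH2, THF) masks it as the vinyl group in (2R,4S,5R)-2-phenyl-4-vinyl-1,3-dioxan-5-ol F4. Dess–Martin oxidation gives (2R,4S)-2-phenyl-4-vinyl-1,3-dioxan-5-one F5. Ozonolysis (O3, CH2Cl2, −78 °C; then PPh3) releases 4 cold and acid-free for direct use in step 7.

Step 8. DDQ may oxidise the free allylic C5 alcohol, or close a p-methoxybenzylidene acetal between O1 and O2 instead of freeing the C2 hydroxyl. The fallback runs from 13 back to 15 and removes the oxidisable alcohol before a non-oxidative deprotection. Benzoylation of the C5 hydroxyl (BzCl, pyridine) gives the C5-benzoate PMB ether F6. Lewis-acid cleavage of the PMB ether with MgBr2·OEt2 and Me2S gives the C2 alcohol F7. A second benzoylation (BzCl, pyridine, DMAP) gives 15.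

**Further compounds**

F1 | step 7 | (2R,4S)-4-[(1S)-1-hydroxyprop-2-en-1-yl]-2-phenyl-1,3-dioxan-5-one | C=C[C@H](O)[C@@H]1O[C@H](c2ccccc2)OCC1=O
F2 | step 7 | 5-[1-(benzoyloxy)prop-2-enyl]-5-hydroxy-4-[(1S)-1-hydroxyprop-2-enyl]-2-phenyl-1,3-dioxane, C1 and C2 as in 17 | C=C[C@H](O)[C@@H]1O[C@H](c2ccccc2)OC[C@@]1(O)[C@H](OC(=O)c2ccccc2)C=C
F3 | step 7 | C5-epimeric C2-monobenzoate of 14 | O1C[C@@]2(O)[C@H](OC(=O)c3ccccc3)C=C[C@H](O)[C@@H]2O[C@@H]1c1ccccc1
F4 | step 2 | (2R,4S,5R)-2-phenyl-4-vinyl-1,3-dioxan-5-ol | C=C[C@@H]1O[C@H](c2ccccc2)OC[C@H]1O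
F5 | step 2 | (2R,4S)-2-phenyl-4-vinyl-1,3-dioxan-5-one | C=C[C@@H]1O[C@H](c2ccccc2)OCC1=O
F6 | step 8 | C5-benzoate of 13 (PMB ether at O2, C1 hydroxyl free) | O1C[C@@]2(O)[C@H](OCc3ccc(OC)cc3)C=C[C@@H](OC(=O)c3ccccc3)[C@@H]2O[C@@H]1c1ccccc1
F7 | step 8 | C5-monobenzoate of 14 (free OH at C1 and C2) | O1C[C@@]2(O)[C@H](O)C=C[C@@H](OC(=O)c3ccccc3)[C@@H]2O[C@@H]1c1ccccc1
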